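**Plan**

- Retrosynthetic cuts, in order: the 5‑O‑methyl group is put back (last step is a chelation‑controlled 5‑O‑demethylation); the C2–phenyl bond (conjugate addition to a chromone); the bond between the benzylic CH2 on C8 and the phenol‑ring carbon next to C–OH; the pyranone bonds O1–C2/C2–C3; the C8–formyl and C4a–acetyl bonds, back to 3,4,5‑trimethoxyphenol.
- Enabling feature: the pendant ring is a benzene with OH and OMe para to each other and the CH2 on the carbon ortho to C–OH. It is therefore the aromatic tautomer of a 2‑alkylidene‑cyclohexane‑1,4‑dione mono(methyl enol ether): C–OH is the ketone carbon, the CH2‑bearing carbon is its α‑carbon, and C–OMe is the ketal carbon of 4,4‑dimethoxycyclohexanone. The CH2 is a formyl carbon on C8.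
- Helpers: the flavanone is held at the chromone oxidation level during the enolate step (no acidic C3–H, no stereocentre to lose); the dimethyl ketal is the latent aryl methyl ether.
- Forward order: ring A comes from 3,4,5‑trimethoxyphenol (acetyl, then formyl on its two free carbons); the pyranone ring is closed third; the cyclohexanone is attached by aldol addition and aromatised in the same flask; the C2–C3 unit is saturated next; the 5‑OH is freed last.
- Stereochemistry: the only stereocentre (C2, S) comes from catalyst control in a Pd/(R)‑t‑BuPyOx conjugate addition of phenylboronic acid; the last step is base‑free and should not scramble it.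

Key step: step 4

Remark: the (R)‑ligand is chosen by carrying over the facial preference this catalyst shows with cyclic enones; if the chromone responds in the opposite sense, the (S)‑ligand is used instead.

**Route**

Step 1
Reactants: 1 3,4,5-trimethoxyphenol
Product: 2 1-(6-hydroxy-2,3,4-trimethoxyphenyl)ethan-1-one
Conditions: AcOH, BF3·OEt2, 85 °C; then H2O
Reagents that add atoms: acetic acid, CC(=O)O
Why: BF3‑mediated Friedel–Crafts (Fries‑type) C‑acetylation should occur at one of the two equivalent ortho carbons, the only free ring positions, and the chelated ketone deactivates the product against a second acylation.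

Step 2
Reactants: 2 1-(6-hydroxy-2,3,4-trimethoxyphenyl)ethan-1-one
Product: 3 3-acetyl-2-hydroxy-4,5,6-trimethoxybenzaldehyde
Conditions: Cl2CHOMe, TiCl4, CH2Cl2, 0 °C → rt; then aq. HCl
Reagents that add atoms: dichloromethyl methyl ether, COC(Cl)Cl; water, O
Why: Rieche formylation should deliver the electrophile to the single remaining ring carbon, which is ortho to the titanium‑bound phenol oxygen and activated by an ortho and a para methoxy group, and aqueous work‑up releases the aldehyde.

Step 3
Reactants: 3 3-acetyl-2-hydroxy-4,5,6-trimethoxybenzaldehyde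
Product: 5 5,6,7-trimethoxy-4-oxo-4H-chromene-8-carbaldehyde, via enaminone 4 (not isolated)
Conditions: Me2NCH(OMe)2, PhMe, 90 °C; then conc. HCl, CH2Cl2, rt
Reagents that add atoms: N,N-dimethylformamide dimethyl acetal, COC(OC)N(C)C
Why: Condensation of the methyl ketone with the amide acetal to the enaminone, then acid‑promoted 6‑endo addition–elimination of the phenol with loss of dimethylamine, is the standard chromone synthesis, and the aryl aldehyde, having no acidic C–H, should pass unchanged.

Step 4
Reactants: 5 5,6,7-trimethoxy-4-oxo-4H-chromene-8-carbaldehyde; 6 4,4-dimethoxycyclohexan-1-one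
Product: 11 8-(2-hydroxy-5-methoxybenzyl)-5,6,7-trimethoxy-4H-chromen-4-one, via lithium enolate 7 (not isolated), via lithium aldolate 8 (not isolated), via aldol mesylate 9 (not isolated), via benzylidene ketone 10 (not isolated)
Conditions: 6, LDA, THF, −78 °C; 5, −78 °C; MsCl, −78 → 0 °C; Et3N, rt; then TFA (excess), CH2Cl2, rt → 40 °C
Reagents that add atoms: none
Why: Enolate 7 adds to the formyl group of 5 (aldol addition), aldolate 8 is trapped as mesylate 9 and eliminated by Et3N (E1cB) to benzylidene ketone 10, and TFA then ionises the dimethyl ketal to an oxocarbenium ion that loses a proton to the methyl enol ether, whose cross‑conjugated dienone tautomerises irreversibly to the phenol. The closest known reaction types are the aldol condensation/aromatisation of cyclohexane‑1,4‑dione with aryl aldehydes to 2‑benzylhydroquinones and the methanol‑loss aromatisation of 4,4‑dimethoxycyclohexenones (quinone monoketal adducts) to 4‑methoxyphenols. No ring is closed: the six‑membered carbocycle arrives intact in 6 and is only brought to the aromatic level, redox‑neutrally, by loss of the aldehyde oxygen (as mesylate) and one methanol. The two stereocentres of 8 and 9 form without control and are erased, and the alkene geometry of 10 is irrelevant, so the step makes no stereochemical demand. Chemoselectivity between the formyl group and chromone C2/C4 should be secured by the absence of any acidic hydrogen in 5 and by the higher electrophilicity of the aldehyde toward a preformed enolate at −78 °C; regiochemistry is automatic because 6 is symmetrical, either α‑carbon being ortho to the former ketone carbon (C–OH), which is para to the former ketal carbon (C–OMe). Dehydration through the mesylate keeps the sequence free of water, so the ketal should eliminate methanol and not be hydrolysed to the hydroquinone.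

Step 5
Reactants: 11 8-(2-hydroxy-5-methoxybenzyl)-5,6,7-trimethoxy-4H-chromen-4-one; 12 phenylboronic acid
Product: 13 (2S)-8-(2-hydroxy-5-methoxybenzyl)-5,6,7-trimethoxy-2-phenylchroman-4-one
Conditions: Pd(OCOCF3)2 (5 mol %), (R)-t-BuPyOx (6 mol %), NH4PF6 (30 mol %), H2O, ClCH2CH2Cl, 60 °C
Reagents that add atoms: none
Why: In this Pd(II)/pyridine‑oxazoline asymmetric conjugate addition of an arylboronic acid to a chromone, transmetallation gives a cationic phenyl–Pd complex whose enantiodetermining insertion of C2=C3, on the face set by the tert‑butyl group of the (R)‑ligand, should give the (2S) centre, and protonolysis of the Pd enolate under base‑free conditions leaves it intact while tolerating the free phenol.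

Step 6
Reactants: 13 (2S)-8-(2-hydroxy-5-methoxybenzyl)-5,6,7-trimethoxy-2-phenylchroman-4-one
Product: 14 (2S)-5-hydroxy-8-(2-hydroxy-5-methoxybenzyl)-6,7-dimethoxy-2-phenylchroman-4-one
Conditions: BCl3, CH2Cl2, −78 → 0 °C; then H2O
Reagents that add atoms: none
Why: In this chelation‑controlled ether cleavage BCl3 should bind the C4 carbonyl and the peri 5‑methoxy oxygen in a six‑membered chelate so that only this methyl group is removed at low temperature (the phenol merely consumes one equivalent), and without base there is no retro‑oxa‑Michael opening to erode the C2 configuration.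

**Compound list**

1 | 3,4,5-trimethoxyphenol | COc1cc(O)cc(OC)c1OC | starting material
2 | 1-(6-hydroxy-2,3,4-trimethoxyphenyl)ethan-1-one | CC(=O)c1c(O)cc(OC)c(OC)c1OC | intermediate
3 | 3-acetyl-2-hydroxy-4,5,6-trimethoxybenzaldehyde | CC(=O)c1c(O)c(C=O)c(OC)c(OC)c1OC | intermediate
4 | 3-[(E)-3-(dimethylamino)prop-2-enoyl]-2-hydroxy-4,5,6-trimethoxybenzaldehyde (enaminone, not isolated) | CN(C)/C=C/C(=O)c1c(O)c(C=O)c(OC)c(OC)c1OC | intermediate
5 | 5,6,7-trimethoxy-4-oxo-4H-chromene-8-carbaldehyde | O=Cc1c(OC)c(OC)c(OC)c2c1occc2=O | intermediate
6 | 4,4-dimethoxycyclohexan-1-one | COC1(OC)CCC(=O)CC1 | starting material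
7 | lithium 4,4-dimethoxycyclohex-1-en-1-olate (not isolated) | [Li+].[O-]C1=CCC(OC)(OC)CC1 | intermediate
8 | lithium (5,5-dimethoxy-2-oxocyclohexyl)(5,6,7-trimethoxy-4-oxo-4H-chromen-8-yl)methanolate (diastereomer mixture, not isolated) | [Li+].[O-]C(C1CC(OC)(OC)CCC1=O)c1c(OC)c(OC)c(OC)c2c1occc2=O | intermediate
9 | (5,5-dimethoxy-2-oxocyclohexyl)(5,6,7-trimethoxy-4-oxo-4H-chromen-8-yl)methyl methanesulfonate (diastereomer mixture, not isolated) | CS(=O)(=O)OC(C1CC(OC)(OC)CCC1=O)c1c(OC)c(OC)c(OC)c2c1occc2=O | intermediate
10 | 8-[(E)-(5,5-dimethoxy-2-oxocyclohexylidene)methyl]-5,6,7-trimethoxy-4H-chromen-4-one (not isolated) | O=C1CCC(OC)(OC)C/C1=C\c1c(OC)c(OC)c(OC)c2c1occc2=O | intermediate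
11 | 8-(2-hydroxy-5-methoxybenzyl)-5,6,7-trimethoxy-4H-chromen-4-one | COc1ccc(O)c(Cc2c(OC)c(OC)c(OC)c3c2occc3=O)c1 | intermediate
12 | phenylboronic acid | OB(O)c1ccccc1 | starting material
13 | (2S)-8-(2-hydroxy-5-methoxybenzyl)-5,6,7-trimethoxy-2-phenylchroman-4-one | COc1ccc(O)c(Cc2c(OC)c(OC)c(OC)c3c2O[C@H](c2ccccc2)CC3=O)c1 | intermediate
14 | (2S)-5-hydroxy-8-(2-hydroxy-5-methoxybenzyl)-6,7-dimethoxy-2-phenylchroman-4-one | COc1ccc(O)c(Cc2c(OC)c(OC)c(O)c3c2O[C@H](c2ccccc2)CC3=O)c1 | target

**Step count and risks**

Total steps: 6. Longest linear sequence: 6 steps (1 → 14).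

Steps most likely to fail:

1. Step 4. The enolate may add to the chromone C2/C4 positions in competition with the formyl group, the aldolate may revert before it is mesylated, or the ketal may be hydrolysed ahead of methanol loss so that the methyl ether is lost. Fallback, from 5: the ortho‑lithiated phenoxide generated from commercial 2‑bromo‑4‑methoxyphenol (n‑BuLi, 2 equiv, THF, −78 °C) is added to the formyl group to give the diaryl carbinol F1. Ionic hydrogenation of this doubly benzylic, electron‑rich alcohol (Et3SiH, TFA, CH2Cl2, 0 °C → rt) should then give 11, where the route is rejoined.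

2. Step 5. Insertion into the electron‑rich, peri‑substituted chromone may be slow and facial discrimination may erode. Fallback, from 11: a non‑selective conjugate addition (phenylboronic acid, Pd(OCOCF3)2, 2,2′‑bipyridine, aqueous dichloroethane, 60 °C) gives the racemic flavanone F2. This is resolved kinetically by Noyori asymmetric transfer hydrogenation (RuCl(p‑cymene)(TsDPEN), HCO2H/Et3N), using the catalyst enantiomer that reduces the (2R) ketone faster to the cis‑flavan‑4‑ol F3. The unreduced (2S) ketone 13 is separated by chromatography and the route continues from 13.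

3. Step 3. The amide acetal may O‑methylate the phenol or condense at the free formyl group in competition with enaminone formation. Fallback, from 2: the order is inverted. The enaminone F4 is made from 2 (Me2NCH(OMe)2, PhMe, 90 °C) and closed with acid to 5,6,7‑trimethoxychromone F5 before any aldehyde is present. Rieche formylation (Cl2CHOMe, TiCl4, CH2Cl2) at C8, the only unsubstituted benzenoid carbon, then gives 5, where the route is rejoined.

Further compounds
F1 | step 4 | (2-hydroxy-5-methoxyphenyl)(5,6,7-trimethoxy-4-oxo-4H-chromen-8-yl)methanol (racemic) | COc1ccc(O)c(C(O)c2c(OC)c(OC)c(OC)c3c2occc3=O)c1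
F2 | step 5 | rac-8-(2-hydroxy-5-methoxybenzyl)-5,6,7-trimethoxy-2-phenylchroman-4-one | COc1ccc(O)c(Cc2c(OC)c(OC)c(OC)c3c2OC(c2ccccc2)CC3=O)c1
F3 | step 5 | (2R,4R)-8-(2-hydroxy-5-methoxybenzyl)-5,6,7-trimethoxy-2-phenylchroman-4-ol | COc1ccc(O)c(Cc2c(OC)c(OC)c(OC)c3c2O[C@@H](c2ccccc2)C[C@H]3O)c1
F4 | step 3 | (E)-3-(dimethylamino)-1-(6-hydroxy-2,3,4-trimethoxyphenyl)prop-2-en-1-one | CN(C)/C=C/C(=O)c1c(O)cc(OC)c(OC)c1OC
F5 | step 3 | 5,6,7-trimethoxy-4H-chromen-4-one | COc1cc2occc(=O)c2c(OC)c1OC
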